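The runs come from a simulation with made-up constants, noise included.

Whatever substrate is charged stays counted: the share that is product and the share not yet product add up to the whole charge at each moment. A flask can therefore be followed by the share that falls.

| setting | Wednesday's | Saturday's | eta | zeta |
|---|---|---|---|---|
| substrate | 0.16 M | 0.16 M | 0.16 M | 0.16 M |
| reagent | 1.7 equiv | 3.2 equiv | 2.00 equiv | 4.00 equiv |
| remark | run made earlier | run made earlier |  |  |
| time |  |  | 15 min | 15 min |

| Wednesday's: time / min | Wednesday's: product / % | Saturday's: time / min | Saturday's: product / % |
|---|---|---|---|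
| 0.833 | 3 | 1.33 | 13 |
| 2.50 | 8 | 2.00 | 21 |
| 4.00 | 14 | 3.00 | 28 |
| 6.00 | 19 | 4.00 | 34 |
| 10.0 | 26 | 6.00 | 48 |
| 12.0 | 32 | 10.0 | 64 |
| 15.0 | 38 | 15.0 | 79 |

(each reading ± 1.5 percentage points)

* which of the two ends with the higher amount of product, in percent of the substrate charged ("neither" if they lie within 2 percentage points) (eta / zeta / neither)
* product at the end, in percent of the substrate charged, eta
* product at the end, in percent of the substrate charged, zeta

In both runs the share not yet product falls by a roughly steady factor per minute, within the scatter of 1.5 percentage points. Wednesday's last reading gives a turnover time, the time in which that share falls by a factor e (the inverse of a pseudo-first-order constant), of 31.4 min, and Saturday's gives 9.61 min. Two times then matter, the length of the run and the turnover time, and the product share is one minus exp(−run time / turnover time).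

This reckoning takes the inverse turnover time as a straight line in equivalents through the two runs, which for zeta is an extrapolation. Flask eta gets 21.6 min and flask zeta 7.02 min. The run of 15 min is shorter than the first and longer than the second, so eta reaches 50.1% and zeta reaches 88.2%, the higher of the two.

The forecast gives 50% for eta and 89% for zeta, and says “Zeta clearly ends higher”.

The flasks give 48.9% for eta and 85.2% for zeta, so zeta ends higher.

    substrate + reagent → intermediate A (k = 0.450 M⁻¹ s⁻¹)
    intermediate A ⇌ intermediate B (K = 3.00, k = 0.0870 s⁻¹)
    intermediate B ⇌ intermediate C (K = 0.960, k = 0.370 s⁻¹)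
    reagent + intermediate C → product (k = 0.0200 M⁻¹ s⁻¹)
    reagent + intermediate C ⇌ intermediate D (K = 2.60 M⁻¹, k = 0.0670 M⁻¹ s⁻¹)
    crystals ⇌ product, rate k6*(cs6 - [product]) while solid is left; crystals form when [product] > cs6 (solubility = 0.0650 M, k = 0.250 s⁻¹)

Read back, zeta's end gives a turnover time of 7.85 min, longer than the reckoned 7.02 min. Zeta's substrate stands at 0% by then, and the share not yet product stands as intermediates A, B, C and D, together 14.8%. The neighbour is the same flask as zeta with 1.60 equiv of reagent, below Wednesday's charge. The same line gives it 37.0 min, hence 0.405 turnovers and 33.3% product. That flask ends with 32.8% product, and 26.9% stands as intermediate C.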